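**Assumption:** the target has no stereocentre and is achiral (two identical halves), so no stereocontrol is needed.

## Retrosynthetic overview
1. Target 5 ⇒ remove six aryl C–Br bonds (exhaustive electrophilic bromination, last step) ⇒ bis-catechol 4.
2. Bis-catechol 4 ⇒ disconnect one aryl C–O bond per ring, ortho to the existing OH (key disconnection, new peroxydicarbonate ortho-oxygenation) ⇒ bisphenol 1.
3. Both benzene rings and the central CH2–CH2 bond are bought in 1, so no ring and no C–C bond is formed in the route.
4. Order: C–O first, on the electron-rich unhindered ring. C–Br last, because the new OH places every remaining ring position ortho or para to an OH.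

## Route

Step 1
Reactants: 1 4,4'-(ethane-1,2-diyl)diphenol (4,4'-dihydroxybibenzyl)
Product: 4 4,4'-(ethane-1,2-diyl)bis(benzene-1,2-diol), via bis(aryl peroxycarbonate) 2 (not isolated), via bis(catechol monocarbonate) 3 (not isolated)
Conditions: dihexadecyl peroxydicarbonate (2.2 equiv), (CF3)2CHOH/CH2Cl2 1:2, 0 to 25 °C, dark, N2; evaporate; then K2CO3 (10 mol %), degassed MeOH, 25 °C
Reagents that add atoms: dihexadecyl peroxydicarbonate (dicetyl peroxydicarbonate, a bulk polymerisation initiator), CCCCCCCCCCCCCCCCOC(=O)OOC(=O)OCCCCCCCCCCCCCCCC
Why: Proposed new method: ortho C–H oxygenation of a free phenol with a dialkyl peroxydicarbonate; the fluoroalcohol hydrogen-bonds to the carbonyl groups and lowers the O–O sigma* orbital, the phenol oxygen attacks the peroxide bond and expels a monoalkyl carbonate that falls apart to alcohol and CO2 (irreversible, no acid build-up), the aryl peroxycarbonate 2 holds the C=C–O–O–C=O array for a [3,3]-sigmatropic shift that can deliver oxygen only to the ortho carbon, re-aromatisation gives 3, whose electron-poor carbonate slows a second oxygenation and keeps the ring at the catechol level so that no tautomerisation-prone 4-alkyl ortho-quinone is formed, and catalytic methanolysis frees 4 (any simple O-acylated phenol returns to 1 at this stage); the closest known reaction types are the ortho-benzoyloxylation of phenols with dibenzoyl peroxide, the fluoroalcohol-promoted arene C–H oxygenation with cyclic diacyl peroxides and the Lewis-acid-promoted arene oxygenation with peroxydicarbonates; no stereocentre is formed.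

Step 2
Reactants: 4 4,4'-(ethane-1,2-diyl)bis(benzene-1,2-diol)
Product: 5 1,2-bis(2,3,6-tribromo-4,5-dihydroxyphenyl)ethane
Conditions: Br2 (6.2 equiv), AcOH, 20 to 45 °C, dark; then H2O, filter
Reagents that add atoms: bromine, BrBr
Why: Uncatalysed exhaustive electrophilic aromatic bromination, in which each of the three free positions per ring is ortho or para to a free OH (as in catechol to tetrabromocatechol), any transient ortho-quinone re-adds HBr to the same bromocatechol, and the dark ionic conditions with near-stoichiometric Br2 spare the benzylic CH2 groups; no stereocentre is formed.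

## Compound list
1 | 4,4'-(ethane-1,2-diyl)diphenol | Oc1ccc(CCc2ccc(O)cc2)cc1 | starting material
2 | 1,2-bis[4-(hexadecyloxycarbonylperoxy)phenyl]ethane | CCCCCCCCCCCCCCCCOC(=O)OOc1ccc(CCc2ccc(OOC(=O)OCCCCCCCCCCCCCCCC)cc2)cc1 | intermediate (not isolated)
3 | 1,2-bis[3-(hexadecyloxycarbonyloxy)-4-hydroxyphenyl]ethane | CCCCCCCCCCCCCCCCOC(=O)Oc1cc(CCc2ccc(O)c(OC(=O)OCCCCCCCCCCCCCCCC)c2)ccc1O | intermediate (not isolated)
4 | 4,4'-(ethane-1,2-diyl)bis(benzene-1,2-diol) | Oc1ccc(CCc2ccc(O)c(O)c2)cc1O | intermediate
5 | 1,2-bis(2,3,6-tribromo-4,5-dihydroxyphenyl)ethane | Oc1c(O)c(Br)c(CCc2c(Br)c(O)c(O)c(Br)c2Br)c(Br)c1Br | target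

## Step count and risks
Total step count: 2. Longest linear sequence: 2.

The route has only two steps, so both are listed in order of risk and there is no third step to rank.

1. **Step 1 (the proposed new step).**
   - Risks: the polar O–O attack may be too slow at 25 °C. Electron transfer or peroxide homolysis may give phenoxyl coupling products. Mono- and bis-oxygenated material may form as a mixture.
   - Fallback (known chemistry): it sets out from 1. 2-Iodoxybenzoic acid (2.2 equiv) in DMF at 25 °C, the established ortho-oxygenation of phenols by a pentavalent iodine reagent, gives the bis(ortho-quinone) 4,4'-(ethane-1,2-diyl)bis(cyclohexa-3,5-diene-1,2-dione) F1. This is reduced in the same flask with aqueous Na2S2O4, and the fallback comes back to the route at 4.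

2. **Step 2.**
   - Risks: penta-brominated material may precipitate before the last hindered position reacts. Excess Br2 may attack ipso to the alkyl group and cause benzylic bromination through a quinone methide.
   - Fallback (protect, brominate, deprotect): it sets out from 4. MeI and K2CO3 in acetone give 1,2-bis(3,4-dimethoxyphenyl)ethane F2. Excess Br2 with FeBr3 (10 mol %) in refluxing CH2Cl2 gives 1,2-bis(2,3,6-tribromo-4,5-dimethoxyphenyl)ethane F3. Partial demethylation at this stage does no harm. BBr3 in CH2Cl2 from −78 to 25 °C then cleaves the four ethers, and the fallback comes back to the route at 5.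

## Further compounds
F1 | step 1 | 4,4'-(ethane-1,2-diyl)bis(cyclohexa-3,5-diene-1,2-dione) | O=C1C(=O)C=C(CCC2=CC(=O)C(=O)C=C2)C=C1
F2 | step 2 | 1,2-bis(3,4-dimethoxyphenyl)ethane | COc1ccc(CCc2ccc(OC)c(OC)c2)cc1OC
F3 | step 2 | 1,2-bis(2,3,6-tribromo-4,5-dimethoxyphenyl)ethane | COc1c(OC)c(Br)c(CCc2c(Br)c(OC)c(OC)c(Br)c2Br)c(Br)c1Br
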